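The earlier runs and the new flask are calculated for an exercise; the scatter is artificial.

Count the partner.

| flask | starting material | coupling partner | remark | time |
|---|---|---|---|---|
| east | 0.030 M (in portions, 2) | 1.3 equiv | the very flask that is asked about, followed so far; portions every 2.0 h |  |
| north-west | 0.020 M (in portions, 2) | 1.3 equiv | run made earlier; portions every 2.0 h |  |
| flask | 0.030 M (in portions, 2) | 1.30 equiv | the portions of starting material follow each other after 2.0 h, the first at the start | 10 d |

| run | time / d | starting material / % | product / % |
|---|---|---|---|
| east | 0.208 | 37.6 | 12.8 |
| east | 0.625 | 35.0 | 38.3 |
| east | 1.04 | 34.8 | 50.4 |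
| east | 1.67 | 35.4 | 59.5 |
| east | 2.50 | 35.8 | 63.7 |
| east | 3.00 | 34.3 | 63.6 |
| east | 4.00 | 35.0 | 64.9 |
| north-west | 0.833 | 42.2 | 40.3 |
| north-west | 1.25 | 42.9 | 48.3 |
| north-west | 1.67 | 41.3 | 53.2 |
| north-west | 3.00 | 41.9 | 57.5 |
| north-west | 4.00 | 41.9 | 57.2 |
| north-west | 6.00 | 43.5 | 57.4 |
| north-west | 10.0 | 42.4 | 57.6 |

(standard deviation of a reading: 0.5 percentage points)

* concentration of starting material at 10 d, in M
* concentration of product at 10 d, in M

I build the east flask, which is the flask asked about, one process at a time. With the main step alone, starting material and coupling partner to product, 1.30 equiv of partner is more than the charge needs, so I reckon [starting material] at nothing and [product] at 0.030 M.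

Next I add a hidden intermediate. East accounts for 50.4 % of its charge at 0.208 d and 99.9 % at 4.00 d, so this step delays the product without changing the final number.

Last I add a first-order loss of partner, my own assumption. Coupling then goes with [starting material] × [partner] and the loss with [partner], and the two ends join in one balance, treating both portions as one charge:

partner lost = 0.0390 M − 0.0195 M = 0.0195 M

K = partner lost / ln([starting material] charged / [starting material] left) = 0.0186 M

This K is the even-split level: the [starting material] at which partner, on this lumped view, goes equally to coupling and to loss. East's whole charge stands above it and its plateau reading below it. North-west reads 0.0165 M, a lower figure, so I carry K as a rough one. North-west stays flat to 10.0 d, so I carry the east plateau forward.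

The forecast says 0.0105 M and 0.0195 M, judging that “the partner or an active agent is probably lost in a competing process”. My number comes from the same readings and is the same.

The flask gives 0.0105 M and 0.0195 M.

    starting material + coupling partner → intermediate + by-product (k = 31.6 M⁻¹ h⁻¹)
    intermediate → product (k = 0.0658 h⁻¹)
    coupling partner → decomposed reagent (k = 0.308 h⁻¹)

The forecast stands, and in the flask the partner, at 0 %, is the limiting reagent despite its excess. The neighbouring flask with 2.20 equiv of partner, all else the same, ends at 0.00368 M of starting material and 0.0263 M of product. In that flask K × ln([starting material] charged / [starting material] left) gives 0.0390 M, against 0.0397 M of decomposed reagent.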